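## The problem

Target 14 is a 2-aryl-3-methyl-2,3-dihydro-1,4-benzodioxine. A dioxane (ring B) is fused to a benzene (ring A) that carries a methoxy group at C5 and an allyl group at C7, and C2 bears a 4-hydroxy-3,5-dimethoxyphenyl group (ring C). The two ring oxygens differ: O4, bonded to the methyl-bearing C3, is flanked by the C5 methoxy group, whereas O1, bonded to the benzylic C2, has a free ortho position. Any union of a catechol with a two-carbon unit must tell them apart. C2 and C3 are both R and trans. Only C2 is labile: once the para phenol of ring C is free, the C2–O1 bond can open to a quinone methide and reclose. C3 can therefore steer C2 to trans, but C2 cannot correct C3, so a cis isomer with the wrong C3 would equilibrate to the enantiomer of 14. The terminal allyl group (double-bond migration, hydrogenation, carbene addition), the electron-rich phenol and the acid-labile para-oxybenzylic C2–O1 ether limit what can be done late. The enabling feature is that O1–C2–C3–O4 is, atom for atom, the ethylidene acetal O1–C3–O4 of the ring A catechol with an ArCH unit (C2) inserted into its O1–C3 bond. This invites a carbene ring expansion of a five-membered acetal to ring B.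

## Retrosynthesis

**14 ⇒ 13.** Only the acyl–oxygen bond of an aryl acetate is cut. The phenol stays masked to the end because a free O–H would be taken by the carbene and because the free para-phenol is what makes C2 labile. An acetate is preferred to a silyl or alkyl ether: it lowers the electron density of ring C, which tempers both the diazo compound and the ionisability of C2–O1. It also leaves under conditions that spare the allyl group. The forward step must be a short, cold, mildly basic solvolysis.

**13 ⇒ 12.** The C7–allyl bond is cut, giving aryl bromide 12. The allyl group cannot be present earlier, since a terminal alkene accepts a carbene more readily than an ether oxygen does. Bromine is the better placeholder than an ester or a protected alcohol: it is already present in a commercial ring A building block, slightly deactivates ring A towards the carbene, and is exchanged for allyl in one neutral palladium-catalysed coupling. The forward step must avoid double-bond migration and loss of the acetate.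

**12 ⇒ 5 + 11.** The central cut breaks O1–C2 and C2–C3 and so removes C2 from ring B. What remains is the racemic ethylidene acetal 5 and the achiral aryldiazomethane 11.
- The neighbouring two-bond cuts are weaker. Cutting O1–C2 together with O4–C3 (catechol plus a 1,2-dielectrophile) leaves the two catechol oxygens undifferentiated. Cutting one aryl–oxygen bond requires each stereocentre to be built separately in an open chain.
- This cut uses the crowding of one acetal oxygen by the methoxy group to fix the regiochemistry, and it makes the ring, two skeletal bonds and both stereocentres in one catalytic event.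
- The forward reaction asks a chiral dirhodium carboxylate to convert 11 into a carbene, have it attacked by the unhindered acetal oxygen of 5, and steer the [1,2]-shift of the acetal carbon so that trans-(2R,3R)-12 results. The stereocentre of 5 is erased on the way.

**11 ⇒ 10 ⇒ 9 ⇒ 7 + 8; 7 ⇒ 6.** Compound 11 is too labile to store. It is traced through its precursor salt 10 to tosylhydrazone 9, from which it is released slowly in the reaction flask. Compound 9 comes from aldehyde 7 and p-toluenesulfonyl hydrazide 8. Aldehyde 7 is the O-acetate of syringaldehyde 6, which already has the full substitution pattern of ring C. Acetylation precedes hydrazone formation so that the acylating agent never meets the hydrazone N–H.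

**5 ⇒ 3 + 4; 3 ⇒ 2 ⇒ 1.** Acetal 5 is cut at both acetal C–O bonds to catechol 3 and 1,1-dimethoxyethane 4. Acid-catalysed acetal exchange is chosen over alkylation with a geminal dihalide because a secondary dihalide is prone to elimination. Catechol 3 follows from commercial salicylaldehyde 1 by exchange of formyl for hydroxyl (Dakin oxidation through formate 2). Compound 1 carries bromine and methoxy exactly where needed, so no aromatic substitution has to be controlled.

## Roads not taken

**Alternative 1:** The cut is the aryl–oxygen bond O1–C8a.
- Forward step: the bromo alcohol A2, (1R,2R)-2-[2-bromo-6-methoxy-4-(prop-2-en-1-yl)phenoxy]-1-[3,5-dimethoxy-4-(methoxymethoxy)phenyl]propan-1-ol, is cyclised with CuI (copper iodide), 3,4,7,8-tetramethyl-1,10-phenanthroline and Cs2CO3 in hot toluene. The product is A1, (2R,3R)-7-allyl-2-[3,5-dimethoxy-4-(methoxymethoxy)phenyl]-5-methoxy-3-methyl-2,3-dihydro-1,4-benzodioxine; acid then removes the MOM group.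
- Merits: both stereocentres exist before the ring closes and are not touched by it. Each oxygen is attached individually, so regiochemistry is certain. The allyl group is present from the start, so no late coupling is needed. The key step is a known reaction type.
- Weak points: A2 needs each stereocentre to be set in a separate operation and a long linear sequence. The coupling joins a secondary benzylic alkoxide with β-hydrogen to an electron-rich, ortho-alkoxy aryl bromide, where oxidation of the alcohol and reduction of the bromide compete. Cs2CO3 above 100 °C can move the allyl double bond into conjugation. The final acid step meets an acid-labile C2–O1 ether.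
- Comparison: this road is better in stereochemical and regiochemical certainty and in the precedent for its ring closure. The chosen plan sets against it a shorter and more convergent sequence from two simple aldehydes and the formation of the ring and both stereocentres in one catalytic step. A chiral-pool fallback that reaches 12 by known reactions covers its stereochemical risk.

**Alternative 2:** The cut is the aryl–oxygen bond O4–C4a.
- Forward step: the C3 alkoxide of A4, methyl 4-bromo-3-{(1R,2R)-1-[4-(2,2-dimethylpropanoyloxy)-3,5-dimethoxyphenyl]-2-hydroxypropoxy}-5-methoxybenzoate, displaces the bromide with CuI (copper iodide), 1,10-phenanthroline and Cs2CO3. The product is A3, methyl (2R,3R)-2-[3,5-dimethoxy-4-(pivaloyloxy)phenyl]-5-methoxy-3-methyl-2,3-dihydro-1,4-benzodioxine-7-carboxylate.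
- Merits: the para ester activates the bromide, the stereocentres are again set beforehand, and the reaction class is known.
- Weak points: the bromide sits between a methoxy group and a bulky benzylic ether, the most hindered arrangement possible for a secondary alkoxide. The benzylic ether of A4 must be made at an ionisable benzylic carbon, where configuration is easily lost. The C7 ester is the wrong group: turning it into allyl costs several steps (reduction, activation, vinyl coupling), during which the pivalate is also at risk.
- Comparison: it shares the stereochemical certainty of Alternative 1 but has no other advantage. It is clearly longer than the chosen plan, whose bromine placeholder becomes allyl in one step.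

**Alternative 3:** The cut is C3–O4 together with one C–H bond of the methyl group.
- Forward step: the allylic aryl ether A6, 4-bromo-2-methoxy-6-({(1S)-1-[3,5-dimethoxy-4-(triisopropylsilyloxy)phenyl]prop-2-en-1-yl}oxy)phenol, undergoes Markovnikov hydroalkoxylation by hydrogen-atom transfer with Co(salen), N-fluoro-2,4,6-trimethylpyridinium tetrafluoroborate and PhSiH3. The product is A5, (2R,3R)-7-bromo-2-[3,5-dimethoxy-4-(triisopropylsilyloxy)phenyl]-5-methoxy-3-methyl-2,3-dihydro-1,4-benzodioxine.
- Merits: room-temperature conditions, a short substrate, a key step close to known hydroalkoxylations of alkenyl phenols, and the same bromide end game as the chosen plan.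
- Weak points: C3, the centre that cannot be corrected later, is formed only by induction from C2. The C2–O1 bond of A6 is both benzylic and allylic, so ionisation and aromatic Claisen rearrangement threaten its configuration. The N-fluoropyridinium oxidant meets an electron-rich free phenol.
- Comparison: its key step has closer precedent than the chosen one, and the step count is similar. The chosen plan sets against it that it needs no pre-formed, fragile stereocentre and creates both centres in one catalyst-bound event.

Key step: step 5

Assumption: Rh2(PTAD)4 is written because phthalimido-amino-acid carboxylates of divalent rhodium are the class best suited to carbenes without an acceptor group. Its sense of induction here cannot be predicted, and the catalyst enantiomer that favours the (2R,3R) product is chosen by trial.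

## Route

Step 1
Reactants: 1 5-bromo-2-hydroxy-3-methoxybenzaldehyde
Product: 3 5-bromo-3-methoxybenzene-1,2-diol, via aryl formate 2 (not isolated)
Conditions: 30% aq H2O2 (1.2 equiv), NaOH (1.1 equiv), H2O, 0 °C to rt, argon; then 1 M HCl
Reagents that add atoms: hydrogen peroxide, OO
Why: Dakin oxidation: hydroperoxide adds to the aldehyde, the electron-rich aryl group migrates to oxygen, and formate 2 is saponified in the same pot. No stereocentre is involved; argon protects the air-sensitive catechol.

Step 2
Reactants: 3 5-bromo-3-methoxybenzene-1,2-diol; 4 1,1-dimethoxyethane (acetaldehyde dimethyl acetal)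
Product: 5 6-bromo-4-methoxy-2-methyl-1,3-benzodioxole (racemic)
Conditions: 4 (3 equiv), p-TsOH·H2O (5 mol %), toluene, 90 °C, Soxhlet with 4 Å molecular sieves
Reagents that add atoms: none
Why: Acid-catalysed transacetalisation, the ethylidene counterpart of catechol acetonide formation, driven by removal of methanol on the sieves. The acetal stereocentre is made racemic on purpose, since step 5 erases it.

Step 3
Reactants: 6 syringaldehyde (4-hydroxy-3,5-dimethoxybenzaldehyde)
Product: 7 4-formyl-2,6-dimethoxyphenyl acetate
Conditions: Ac2O, pyridine, DMAP (cat.), CH2Cl2, 0 °C to rt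
Reagents that add atoms: acetic anhydride, CC(=O)OC(C)=O
Why: Standard O-acetylation of a phenol; the aldehyde is not affected.

Step 4
Reactants: 7 4-formyl-2,6-dimethoxyphenyl acetate; 8 p-toluenesulfonyl hydrazide
Product: 9 2,6-dimethoxy-4-[(E)-{2-[(4-methylphenyl)sulfonyl]hydrazinylidene}methyl]phenyl acetate
Conditions: 8 (1.0 equiv), MeOH, rt
Reagents that add atoms: none
Why: Condensation of the aldehyde with the sulfonyl hydrazide should give the crystalline (E)-tosylhydrazone. One equivalent of 8 at room temperature keeps the aryl acetate from being attacked.

Step 5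
Reactants: 9 2,6-dimethoxy-4-[(E)-{2-[(4-methylphenyl)sulfonyl]hydrazinylidene}methyl]phenyl acetate; 5 6-bromo-4-methoxy-2-methyl-1,3-benzodioxole (racemic)
Product: 12 4-[(2R,3R)-7-bromo-5-methoxy-3-methyl-2,3-dihydro-1,4-benzodioxin-2-yl]-2,6-dimethoxyphenyl acetate, via sodium tosylhydrazonide 10 (not isolated), via aryldiazomethane 11 (not isolated)
Conditions: NaH (1.0 equiv), THF, 0 °C, then evaporation; 5 (3 equiv), Rh2(PTAD)4 (1 mol %) as the single enantiomer that gives (2R,3R)-12, BnEt3NCl (10 mol %), toluene, 35 °C
Reagents that add atoms: none
Why: Proposed new method: salt 10 loses sulfinate (Bamford–Stevens) and releases 11 slowly; the rhodium carbene from 11 is attacked by the unhindered acetal oxygen O1 of 5 to give a rhodium-bound oxonium ylide, the O1–C(acetal) bond ionises, and C–C bond formation between the benzylic carbon and the oxocarbenium carbon completes a [1,2]-Stevens shift that inserts ArCH into the O1–C bond; the closest known reactions are the Rh2(OAc)4- or copper-catalysed ring expansions of 1,3-dioxolanes and 2-aryl-1,3-dioxanes with diazo esters and the copper-catalysed enantioselective expansion of oxetanes to tetrahydrofurans, none of which uses an acceptor-free aryl carbene or a benzodioxole. Ring B closes by 6-endo-trig attack of the rhodium-bearing carbon C2 on the O4-stabilised oxocarbenium carbon C3, a net five-to-six ring expansion. C2 is under catalyst control: the chiral carboxylate pocket decides which face of the carbene the oxygen attacks, and because the carbene has no acceptor to stabilise a metal-free ylide, rhodium should stay on carbon until the C–C bond forms. C3 is set relative to C2 in the cyclic transition state, which places aryl and methyl pseudo-equatorial and should favour trans, while the configuration of racemic 5 is lost in the planar oxocarbenium ion. Regioselectivity rests on the methoxy group that crowds the other acetal oxygen; chemoselectivity rests on bromine in place of allyl (no alkene to cyclopropanate, a deactivated arene), on the acetate (no O–H insertion, a less electron-rich diazo compound), on the excess of 5 and on the slow release of 11, which limits carbene dimerisation. Any cis isomer is removed by chromatography at this stage, because later equilibration at C2 would turn a cis isomer with the wrong C3 into the enantiomer of the target.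

Step 6
Reactants: 12 4-[(2R,3R)-7-bromo-5-methoxy-3-methyl-2,3-dihydro-1,4-benzodioxin-2-yl]-2,6-dimethoxyphenyl acetate
Product: 13 4-[(2R,3R)-5-methoxy-3-methyl-7-(prop-2-en-1-yl)-2,3-dihydro-1,4-benzodioxin-2-yl]-2,6-dimethoxyphenyl acetate
Conditions: allylSnBu3 (1.5 equiv), Pd(PPh3)4 (5 mol %), toluene, 100 °C
Reagents that add atoms: allyltributylstannane, C=CC[Sn](CCCC)(CCCC)CCCC
Why: Stille coupling: zerovalent palladium inserts into the unhindered C7–Br bond, allyl is transferred from tin, and reductive elimination follows. The neutral conditions leave the acetate and both stereocentres untouched; the reaction is stopped at full conversion to limit double-bond migration.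

Step 7
Reactants: 13 4-[(2R,3R)-5-methoxy-3-methyl-7-(prop-2-en-1-yl)-2,3-dihydro-1,4-benzodioxin-2-yl]-2,6-dimethoxyphenyl acetate
Product: 14 4-[(2R,3R)-5-methoxy-3-methyl-7-(prop-2-en-1-yl)-2,3-dihydro-1,4-benzodioxin-2-yl]-2,6-dimethoxyphenol
Conditions: K2CO3 (0.3 equiv), MeOH, 0 °C to rt; then aq NH4Cl
Reagents that add atoms: none
Why: Base-catalysed transesterification of the aryl acetate with methanol. The exposure is kept short and cold because the freed para-phenoxide can open C2–O1 to a quinone methide; that path can only return the trans isomer with C3 unchanged, but methanol could intercept it.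

## Compound list

1 | 5-bromo-2-hydroxy-3-methoxybenzaldehyde | COc1cc(Br)cc(C=O)c1O | starting material
2 | 5-bromo-2-hydroxy-3-methoxyphenyl formate | O=COc1cc(Br)cc(OC)c1O | intermediate (not isolated)
3 | 5-bromo-3-methoxybenzene-1,2-diol | COc1cc(Br)cc(O)c1O | intermediate
4 | 1,1-dimethoxyethane | CC(OC)OC | starting material
5 | 6-bromo-4-methoxy-2-methyl-1,3-benzodioxole (racemic) | CC1Oc2cc(Br)cc(OC)c2O1 | intermediate
6 | syringaldehyde (4-hydroxy-3,5-dimethoxybenzaldehyde) | COc1cc(C=O)cc(OC)c1O | starting material
7 | 4-formyl-2,6-dimethoxyphenyl acetate | COc1cc(C=O)cc(OC)c1OC(C)=O | intermediate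
8 | p-toluenesulfonyl hydrazide | Cc1ccc(cc1)S(=O)(=O)NN | starting material
9 | 2,6-dimethoxy-4-[(E)-{2-[(4-methylphenyl)sulfonyl]hydrazinylidene}methyl]phenyl acetate | COc1cc(/C=N/NS(=O)(=O)c2ccc(C)cc2)cc(OC)c1OC(C)=O | intermediate
10 | sodium salt of 9, deprotonated at the sulfonamide nitrogen | COc1cc(/C=N/[N-]S(=O)(=O)c2ccc(C)cc2)cc(OC)c1OC(C)=O.[Na+] | intermediate (not isolated)
11 | 4-(diazomethyl)-2,6-dimethoxyphenyl acetate | [N-]=[N+]=Cc1cc(OC)c(OC(C)=O)c(OC)c1 | intermediate (not isolated)
12 | 4-[(2R,3R)-7-bromo-5-methoxy-3-methyl-2,3-dihydro-1,4-benzodioxin-2-yl]-2,6-dimethoxyphenyl acetate (trans) | Brc1cc(OC)c2c(c1)O[C@H](c1cc(OC)c(OC(C)=O)c(OC)c1)[C@@H](C)O2 | intermediate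
13 | 4-[(2R,3R)-5-methoxy-3-methyl-7-(prop-2-en-1-yl)-2,3-dihydro-1,4-benzodioxin-2-yl]-2,6-dimethoxyphenyl acetate (trans) | C=CCc1cc(OC)c2c(c1)O[C@H](c1cc(OC)c(OC(C)=O)c(OC)c1)[C@@H](C)O2 | intermediate
14 | 4-[(2R,3R)-5-methoxy-3-methyl-7-(prop-2-en-1-yl)-2,3-dihydro-1,4-benzodioxin-2-yl]-2,6-dimethoxyphenol (trans) | C=CCc1cc(OC)c2c(c1)O[C@H](c1cc(OC)c(O)c(OC)c1)[C@@H](C)O2 | target

## Step count and risks

Total: 7 steps. Longest linear sequence: 5 steps (1 → 3 → 5 → 12 → 13 → 14, or equally 6 → 7 → 9 → 12 → 13 → 14).

**Step 5 (key step, proposed new method).**
- What may go wrong: the carbene is consumed by dimerisation with a second molecule of 11, or by the sulfinate, faster than the weakly basic aryl acetal oxygen intercepts it. Hydride abstraction from the acetal C–H (formal C–H insertion) may compete. Stereocontrol is lost if rhodium leaves the ylide before the C–C bond forms, which would give racemic or cis-rich material. Ylide formation at the crowded oxygen would erode regioselectivity.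
- Fallback (known chemistry, chiral pool; sets out from 1 and returns at 12):
  - Mitsunobu etherification of the phenol of 1 with ethyl (S)-lactate (PPh3, DIAD, THF) proceeds with inversion. It gives ethyl (2R)-2-(4-bromo-2-formyl-6-methoxyphenoxy)propanoate F1 and fixes C3 and the O4–C3 bond.
  - Baeyer–Villiger oxidation of the aldehyde with mCPBA gives ethyl (2R)-2-[4-bromo-2-(formyloxy)-6-methoxyphenoxy]propanoate F2.
  - i-Bu2AlH (CH2Cl2, −78 °C) cleaves the formate and reduces the ester to the aldehyde level. The freed phenol closes to the lactol (3R)-7-bromo-5-methoxy-3-methyl-2,3-dihydro-1,4-benzodioxin-2-ol F3.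
  - Separately, commercial 4-bromo-2,6-dimethoxyphenol is protected (MOMCl, i-Pr2NEt) as 5-bromo-1,3-dimethoxy-2-(methoxymethoxy)benzene F4. Mg in THF converts it into [3,5-dimethoxy-4-(methoxymethoxy)phenyl]magnesium bromide F5.
  - Excess F5 opens lactol F3 and gives (2R)-2-(4-bromo-2-hydroxy-6-methoxyphenoxy)-1-[3,5-dimethoxy-4-(methoxymethoxy)phenyl]propan-1-ol F6 as a mixture of C1 epimers.
  - CF3CO2H in CH2Cl2 removes the MOM group and ionises the benzylic alcohol. The ortho phenol traps the cation under thermodynamic control to give 4-[(2R,3R)-7-bromo-5-methoxy-3-methyl-2,3-dihydro-1,4-benzodioxin-2-yl]-2,6-dimethoxyphenol F7.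
  - Acetylation of F7 (Ac2O, pyridine) gives 12.

**Step 2.**
- What may go wrong: the oxocarbenium ion attacks the electron-rich ring (C-alkylation) instead of the second hydroxyl, and ring closure stays incomplete because acetal exchange is reversible.
- Fallback (sets out from 3 and returns at 5): double O-alkylation of the catechol with 1,1-dibromoethane and Cs2CO3 in DMF at 80 °C, the geminal dihalide acetalisation used for methylenedioxy rings. It involves no acid and no free oxocarbenium ion, and no new compound arises on this detour (F0).

**Step 6.**
- What may go wrong: the allyl double bond migrates into conjugation with ring A through palladium hydride species at 100 °C, and oxidative addition into the electron-rich aryl bromide is slow.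
- Fallback (reversed polarity; sets out from 12 and returns at 13): Miyaura borylation (B2pin2, PdCl2(dppf), KOAc, 1,4-dioxane, 80 °C) gives 4-[(2R,3R)-5-methoxy-3-methyl-7-(4,4,5,5-tetramethyl-1,3,2-dioxaborolan-2-yl)-2,3-dihydro-1,4-benzodioxin-2-yl]-2,6-dimethoxyphenyl acetate F8. This is coupled with allyl bromide (Pd(PPh3)4, CsF, THF, 50 °C) to give 13. If the acetate is lost under these conditions, the product is 14 itself.

## Further compounds

F1 | step 5 | ethyl (2R)-2-(4-bromo-2-formyl-6-methoxyphenoxy)propanoate | CCOC(=O)[C@@H](C)Oc1c(C=O)cc(Br)cc1OC
F2 | step 5 | ethyl (2R)-2-[4-bromo-2-(formyloxy)-6-methoxyphenoxy]propanoate | CCOC(=O)[C@@H](C)Oc1c(OC=O)cc(Br)cc1OC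
F3 | step 5 | (3R)-7-bromo-5-methoxy-3-methyl-2,3-dihydro-1,4-benzodioxin-2-ol (both C2 epimers) | C[C@H]1Oc2c(OC)cc(Br)cc2OC1O
F4 | step 5 | 5-bromo-1,3-dimethoxy-2-(methoxymethoxy)benzene | COCOc1c(OC)cc(Br)cc1OC
F5 | step 5 | [3,5-dimethoxy-4-(methoxymethoxy)phenyl]magnesium bromide | COCOc1c(OC)cc([Mg]Br)cc1OC
F6 | step 5 | (2R)-2-(4-bromo-2-hydroxy-6-methoxyphenoxy)-1-[3,5-dimethoxy-4-(methoxymethoxy)phenyl]propan-1-ol (both C1 epimers) | COCOc1c(OC)cc(cc1OC)C(O)[C@@H](C)Oc1c(O)cc(Br)cc1OC
F7 | step 5 | 4-[(2R,3R)-7-bromo-5-methoxy-3-methyl-2,3-dihydro-1,4-benzodioxin-2-yl]-2,6-dimethoxyphenol | Brc1cc(OC)c2c(c1)O[C@H](c1cc(OC)c(O)c(OC)c1)[C@@H](C)O2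
F0 | step 2 | none | none
F8 | step 6 | 4-[(2R,3R)-5-methoxy-3-methyl-7-(4,4,5,5-tetramethyl-1,3,2-dioxaborolan-2-yl)-2,3-dihydro-1,4-benzodioxin-2-yl]-2,6-dimethoxyphenyl acetate | CC1(C)OB(OC1(C)C)c1cc(OC)c2c(c1)O[C@H](c1cc(OC)c(OC(C)=O)c(OC)c1)[C@@H](C)O2
A1 | alternative 1 | (2R,3R)-7-allyl-2-[3,5-dimethoxy-4-(methoxymethoxy)phenyl]-5-methoxy-3-methyl-2,3-dihydro-1,4-benzodioxine | C=CCc1cc(OC)c2c(c1)O[C@H](c1cc(OC)c(OCOC)c(OC)c1)[C@@H](C)O2
A2 | alternative 1 | (1R,2R)-2-[2-bromo-6-methoxy-4-(prop-2-en-1-yl)phenoxy]-1-[3,5-dimethoxy-4-(methoxymethoxy)phenyl]propan-1-ol | O[C@H](c1cc(OC)c(OCOC)c(OC)c1)[C@@H](C)Oc1c(Br)cc(CC=C)cc1OC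
A3 | alternative 2 | methyl (2R,3R)-2-[3,5-dimethoxy-4-(pivaloyloxy)phenyl]-5-methoxy-3-methyl-2,3-dihydro-1,4-benzodioxine-7-carboxylate | COC(=O)c1cc(OC)c2c(c1)O[C@H](c1cc(OC)c(OC(=O)C(C)(C)C)c(OC)c1)[C@@H](C)O2
A4 | alternative 2 | methyl 4-bromo-3-{(1R,2R)-1-[4-(2,2-dimethylpropanoyloxy)-3,5-dimethoxyphenyl]-2-hydroxypropoxy}-5-methoxybenzoate | COC(=O)c1cc(OC)c(Br)c(c1)O[C@H](c1cc(OC)c(OC(=O)C(C)(C)C)c(OC)c1)[C@@H](C)O
A5 | alternative 3 | (2R,3R)-7-bromo-2-[3,5-dimethoxy-4-(triisopropylsilyloxy)phenyl]-5-methoxy-3-methyl-2,3-dihydro-1,4-benzodioxine | Brc1cc(OC)c2c(c1)O[C@H](c1cc(OC)c(O[Si](C(C)C)(C(C)C)C(C)C)c(OC)c1)[C@@H](C)O2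
A6 | alternative 3 | 4-bromo-2-methoxy-6-({(1S)-1-[3,5-dimethoxy-4-(triisopropylsilyloxy)phenyl]prop-2-en-1-yl}oxy)phenol | C=C[C@@H](c1cc(OC)c(O[Si](C(C)C)(C(C)C)C(C)C)c(OC)c1)Oc1cc(Br)cc(OC)c1O
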